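## Retrosynthetic overview

1. The α-methylene-γ-butyrolactone (O–C8, C7, C11=C13H2, C12=O) and the seven-membered ring are made together at the end by a carbonylative [2+2+1] union of an aldehyde (C8), the inner π-bond of a terminal allene (C7=C11=C13) and CO (C12). Enabling feature: the lactone is fused through C7–C8 to a cycloheptene whose C1=C5 double bond is shared with the cyclopentene, so the allenylmethyl arm on C5 and the aldehyde arm on C1 sit cis on a rigid tetrasubstituted alkene and only the ring bond C7–C8 is missing.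
2. Allenyl aldehyde ⇐ 2,3-disubstituted 4-oxycyclopentenone: the C5 prop-2-ynyl group comes from a Stork–Danheiser alkylative carbonyl transposition (then Crabbé homologation); the C1 side chain with C10 comes from an amine-catalysed Michael addition of a cyclopentane-1,3-dione to crotonaldehyde.
3. Dione ⇐ cis-fused δ-lactone enone (epoxidation, isomerisation) ⇐ α′-enolate of (S)-4-methyl-4-silyloxycyclopentenone (from (S)-linalool by ring-closing metathesis and allylic oxidation) + an ethyl 2-arylacrylate.
4. Arylacrylate ⇐ 4-bromo-2-iodobenzoic acid + a pentynyl silyl ether; benzylic centre by carboxy-directed asymmetric hydrogenation.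
5. Ring order: benzene (bought) → cyclopentene → δ-lactone → temporary dihydropyran acetal (opened again in step 15) → cycloheptene and γ-lactone together. C4 is bought, C10 and the benzylic carbon are set by catalysis, and C3, C17, C2, C7 and C8 are relayed by substrate control.

Key step: step 20

Assumption: (S)-(+)-linalool of high enantiomeric purity is taken as purchasable; its purity fixes that of C4 and of the whole series.

Notation: locants C1–C15 follow the guaiane skeleton of the target (C1=C5 ring-fusion alkene, C2 acetoxy carbon, C4 quaternary carbinol carbon, C6–C10 seven-membered ring, C11–C13 methylene lactone); C16, C17, C18 are the δ-lactone C=O, CH(aryl) and CH2. Ar1, Ar2, Ar3 = 4-[(tert-butyldiphenylsilyloxy)methyl]-3-[(2R)-5-X-pentan-2-yl]phenyl with X = OSi(tBu)Me2, OH, OAc.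

## Route

Step 1
Reactants: 1 tert-butyldimethyl(pent-4-yn-1-yloxy)silane
Product: 3 2-[5-(tert-butyldimethylsilyloxy)pent-1-en-2-yl]-4,4,5,5-tetramethyl-1,3,2-dioxaborolane, via alkenyl(diisobutyl)alane 2 (not isolated)
Conditions: Ni(dppp)Cl2 (3 mol %), iBu2AlH (1.3 equiv), THF, 0 → 22 °C; then MeOBpin (3 equiv), 0 → 22 °C
Reagents that add atoms: 2-methoxy-4,4,5,5-tetramethyl-1,3,2-dioxaborolane COB1OC(C)(C)C(C)(C)O1
Why: Nickel-catalysed Markovnikov (α-selective) hydroalumination of the terminal alkyne puts aluminium on the internal carbon, and transmetalation to boron with MeOBpin should give the 1,1-disubstituted alkenylboronate (hydroalumination–borylation), the silyl ether being inert to iBu2AlH.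

Step 2
Reactants: 3 alkenylboronate; 4 4-bromo-2-iodobenzoic acid
Product: 5 4-bromo-2-[5-(tert-butyldimethylsilyloxy)pent-1-en-2-yl]benzoic acid
Conditions: Pd(dppf)Cl2 (3 mol %), K3PO4 (3 equiv), 1,4-dioxane/H2O (5:1), 50 °C; citric acid work-up
Reagents that add atoms: none
Why: Suzuki–Miyaura coupling, chemoselective because oxidative addition into the C–I bond is much faster than into the C–Br bond, which is kept for step 6.

Step 3
Reactants: 5 4-bromo-2-[5-(tert-butyldimethylsilyloxy)pent-1-en-2-yl]benzoic acid
Product: 6 4-bromo-2-[(2R)-5-(tert-butyldimethylsilyloxy)pentan-2-yl]benzoic acid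
Conditions: [Ir(cod)(SIPHOX)]B[3,5-(CF3)2C6H3]4 (1 mol %; SIPHOX = spirobiindane phosphine–oxazoline ligand, the enantiomer that delivers the R acid), H2 (6 atm), Et3N (0.5 equiv), MeOH, rt
Reagents that add atoms: none
Why: Carboxy-directed iridium-catalysed asymmetric hydrogenation of a 1,1-disubstituted aryl alkene, in which the ortho carboxylate binds the metal and the chiral ligand differentiates the alkene faces, sets the benzylic (R) centre under catalyst control and leaves the aryl bromide intact.

Step 4
Reactants: 6 4-bromo-2-[(2R)-5-(tert-butyldimethylsilyloxy)pentan-2-yl]benzoic acid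
Product: 7 {4-bromo-2-[(2R)-5-(tert-butyldimethylsilyloxy)pentan-2-yl]phenyl}methanol
Conditions: BH3·SMe2 (2 equiv), THF, 0 °C → rt; MeOH/H2O quench
Reagents that add atoms: none
Why: Borane reduces the carboxylic acid through its acyloxyborane far faster than it touches the aryl bromide or the silyl ether (chemoselective acid reduction).

Step 5
Reactants: 7 {4-bromo-2-[(2R)-5-(tert-butyldimethylsilyloxy)pentan-2-yl]phenyl}methanol
Product: 8 tert-butyl({4-bromo-2-[(2R)-5-(tert-butyldimethylsilyloxy)pentan-2-yl]benzyl}oxy)diphenylsilane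
Conditions: TBDPSCl (1.2 equiv), imidazole (2 equiv), DMF, rt
Reagents that add atoms: tert-butyl(chloro)diphenylsilane CC(C)(C)[Si](Cl)(c1ccccc1)c1ccccc1
Why: Standard silylation of the primary benzylic alcohol; the tert-butyldiphenylsilyl ether is chosen because it should survive the acidic methanol of steps 14 and 15, in which the alkyl silyl ether is removed on purpose.

Step 6
Reactants: 8 aryl bromide
Product: 9 ethyl 2-(Ar1)acetate
Conditions: BrZnCH2CO2Et (1.3 equiv), Pd(dba)2 (2 mol %), P(tBu)3 (2 mol %), THF, rt
Reagents that add atoms: (2-ethoxy-2-oxoethyl)zinc bromide CCOC(=O)C[Zn]Br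
Why: Palladium-catalysed α-arylation of a zinc ester enolate (Reformatsky reagent) with the aryl bromide proceeds under neutral conditions compatible with both silyl ethers.

Step 7
Reactants: 9 ethyl 2-(Ar1)acetate
Product: 10 ethyl 2-(Ar1)prop-2-enoate
Conditions: (CH2O)n (3 equiv), K2CO3 (2 equiv), Bu4NI (10 mol %), toluene, 80 °C
Reagents that add atoms: formaldehyde (as paraformaldehyde) C=O
Why: Aldol addition of the arylacetate enolate to formaldehyde followed by E1cB loss of water (α-methylenation) gives the 2-arylacrylate.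

Step 8
Reactants: 11 (S)-(+)-linalool
Product: 13 trimethyl{[(1S)-1-methylcyclopent-2-en-1-yl]oxy}silane, via (1S)-1-methylcyclopent-2-en-1-ol 12 (not isolated)
Conditions: second-generation Grubbs catalyst RuCl2(=CHPh)(H2IMes)(PCy3) (0.5 mol %), CH2Cl2, 40 °C; then TMSOTf (1.2 equiv), Et3N (1.5 equiv), 0 °C
Reagents that add atoms: trimethylsilyl trifluoromethanesulfonate C[Si](C)(C)OS(=O)(=O)C(F)(F)F
Why: Ring-closing metathesis of the 1,6-diene with loss of 2-methylpropene gives the cyclopentenol without touching the bought carbinol stereocentre (future C4), and silylation in the same flask avoids isolating the volatile alcohol.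

Step 9
Reactants: 13 trimethyl{[(1S)-1-methylcyclopent-2-en-1-yl]oxy}silane
Product: 14 (4S)-4-methyl-4-(trimethylsilyloxy)cyclopent-2-en-1-one
Conditions: Rh2(cap)4 (dirhodium tetracaprolactamate, 1 mol %), tBuOOH (5 equiv, in decane), K2CO3 (0.5 equiv), CH2Cl2, rt
Reagents that add atoms: tert-butyl hydroperoxide CC(C)(C)OO
Why: Dirhodium-catalysed allylic oxidation with tert-butyl hydroperoxide: the ring has a single allylic methylene, and the allyl radical is expected to be trapped at the terminus remote from the quaternary carbon, which gives the 4-silyloxy enone.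

Step 10
Reactants: 14 (4S)-4-methyl-4-(trimethylsilyloxy)cyclopent-2-en-1-one; 10 ethyl 2-(Ar1)prop-2-enoate
Product: 16 ethyl 2-(Ar1)-3-(2-hydroxy-2-methyl-5-oxocyclopent-3-en-1-yl)propanoate (epimers at C3 and C17), via silyl ether Michael adduct 15 (not isolated)
Conditions: LiN(iPr)2 (1.1 equiv), THF, –78 °C; 10, –78 °C; then 1 M HCl, 0 °C
Reagents that add atoms: none
Why: Kinetic deprotonation at the only enolisable position (α′, future C3) and Michael addition of the lithium enolate to the 2-arylacrylate form the C3–C18 bond at –78 °C, where β-elimination of the silyloxy group is slow, and the acidic quench removes the trimethylsilyl ether; C3 and C17 are not controlled here and are corrected in steps 11 and 15.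

Step 11
Reactants: 16 hydroxy ester
Product: 17 cis-fused δ-lactone enone (C17 epimers)
Conditions: CSA (0.1 equiv), toluene, 5 Å molecular sieves, 70 °C
Reagents that add atoms: none
Why: Acid-catalysed lactonisation (transesterification) in which only the C3 epimer with the side chain cis to the tertiary hydroxyl can close the δ-lactone while acid-mediated enolisation of the ketone feeds the other epimer into it, so the cis ring fusion at C3 is set by the ring; base is avoided because the α′-enolate of the product could expel the carboxylate.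

Step 12
Reactants: 17 cis-fused δ-lactone enone
Product: 18 α,β-epoxy ketone
Conditions: tBuOOH (1.5 equiv, in decane), BnNMe3OH (0.1 equiv), THF, 0 °C
Reagents that add atoms: tert-butyl hydroperoxide CC(C)(C)OO
Why: Weitz–Scheffer nucleophilic epoxidation of the enone by the hydroperoxide anion, which with catalytic base at 0 °C should outrun α′-deprotonation; the epoxide configuration is lost in step 13.

Step 13
Reactants: 18 α,β-epoxy ketone
Product: 19 bicyclic lactone cyclopentane-1,3-dione (C2 and C5 carbonyls)
Conditions: Pd(PPh3)4 (5 mol %), dppe (5 mol %), toluene, 80 °C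
Reagents that add atoms: none
Why: Isomerisation of the α,β-epoxy ketone to the β-diketone by zerovalent palladium (C–O oxidative addition at the α-carbon, then β-hydride elimination from the C5 alkoxide) brings C5 to the ketone oxidation level.

Step 14
Reactants: 19 bicyclic lactone 1,3-dione; 20 (E)-but-2-enal
Product: 22 tricyclic methyl acetal (vinylogous ester with enol ether oxygen on C2 and ketone at C5; C10 S), via tricyclic lactol 21 (not isolated)
Conditions: (R)-α,α-diphenylprolinol trimethylsilyl ether (10 mol %), PhCO2H (10 mol %), CH2Cl2, 0 °C → rt; then PPTS (0.1 equiv), MeOH, 3 Å molecular sieves, 0 °C → rt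
Reagents that add atoms: methanol CO
Why: Iminium-catalysed Michael addition of the cyclic 1,3-dione to (E)-crotonaldehyde, in which the diphenyl(silyloxy)methyl group of the (R)-catalyst shields one face of the iminium ion so that C1 adds to the other and sets C10 as S under catalyst control, followed by reversible hemiacetal closure through the less hindered enol oxygen on C2 (which also leaves the more electron-poor α-acyloxy ketone C5 as the acceptor of the vinylogous ester) and fixation as the methyl acetal.

Step 15
Reactants: 22 tricyclic methyl acetal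
Product: 25 enone dimethyl acetal (C2 ketone; C1=C5; C5 prop-2-ynyl; C17 R; aryl = Ar2), via lithium lactone enolate 23 (not isolated), via C5 propargyl carbinol 24 (not isolated)
Conditions: LiN(SiMe3)2 (1.1 equiv), THF, –78 °C; HC≡CCH2MgBr (2.5 equiv, from propargyl bromide, Mg, HgCl2 cat., Et2O), –78 → –20 °C; H2O; then CSA (0.3 equiv), MeOH, 0 °C → rt
Reagents that add atoms: propargyl bromide C#CCBr; methanol CO
Why: Stork–Danheiser alkylative carbonyl transposition in which the acidic α-aryl lactone is first masked as its lithium enolate so that the allenyl Grignard reagent adds (SE2′) only to the C5 carbonyl, protonation of the enolate from the convex face on quench places the aryl group equatorial (C17 R, also the expected thermodynamic epimer), and acid in methanol ionises the tertiary allylic alcohol, collapses the enol ether to the C2 ketone with the C1=C5 double bond, turns C8 into its dimethyl acetal and removes the alkyl silyl ether.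

Step 16
Reactants: 25 enone dimethyl acetal
Product: 26 C2 allylic alcohol (2R; hydroxyl cis to C18)
Conditions: NaBH4 (1.5 equiv), CeCl3·7H2O (1.2 equiv), MeOH, –40 °C
Reagents that add atoms: none
Why: Luche 1,2-reduction, with hydride expected from the convex face anti to the C18 methylene on the adjacent C3, so that the C2 hydroxyl ends up cis to the δ-lactone.

Step 17
Reactants: 26 C2 allylic alcohol
Product: 27 diacetate (C2 OAc; aryl = Ar3)
Conditions: Ac2O (5 equiv), pyridine, DMAP (0.1 equiv), CH2Cl2, rt
Reagents that add atoms: acetic anhydride CC(=O)OC(C)=O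
Why: Acetylation of the secondary allylic and the primary hydroxyl in one operation installs both acetates of the target while the benzylic oxygen stays silylated.

Step 18
Reactants: 27 diacetate
Product: 29 allene (C5 buta-2,3-dienyl), via Mannich base 28 (not isolated)
Conditions: (CH2O)n (2.5 equiv), CuBr (0.5 equiv), iPr2NH (2 equiv), 1,4-dioxane, 100 °C
Reagents that add atoms: formaldehyde (as paraformaldehyde) C=O
Why: Crabbé homologation (copper-mediated Mannich reaction of the terminal alkyne, then 1,5-hydride transfer from the amine and β-elimination) converts the prop-2-ynyl group into the buta-2,3-dienyl group by adding C13, and the hot amine also lets C17 settle as the equatorial-aryl epimer.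

Step 19
Reactants: 29 allene dimethyl acetal
Product: 30 allenyl aldehyde
Conditions: PPTS (0.2 equiv), acetone/H2O (10:1), 45 °C
Reagents that add atoms: water O
Why: Mild acid hydrolysis of the dimethyl acetal unmasks the C8 aldehyde immediately before its use, under conditions that should leave the allene, the allylic acetate and the silyl ether intact.

Step 20
Reactants: 30 allenyl aldehyde
Product: 31 tert-butyldiphenylsilyl ether of the target
Conditions: Ru3(CO)12 (5 mol %), CO (20 atm), 1,4-dioxane, 120 °C
Reagents that add atoms: carbon monoxide [C-]#[O+]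
Why: Proposed new method: oxidative cyclisation of the C8 aldehyde and the internal C7=C11 π-bond of the allene at zerovalent ruthenium should give an oxaruthenacyclopentane, CO then inserts into the Ru–C11 bond (bond C11–C12) and reductive elimination closes C12–O, so that C7–C8 and C11–C12 arise in one catalytic cycle. The closest known reaction type is the hetero-Pauson–Khand cyclocarbonylation of allenyl aldehydes to α-methylene-γ-butyrolactones with Ru3(CO)12/CO or Mo(CO)6, established for five- and six-membered carbocycles; closing a seven-membered ring this way is the untested extension, made reasonable because the tetrasubstituted C1=C5 alkene of the cyclopentene holds both arms cis and leaves few rotatable bonds between the reacting π-systems. Ring closures: the cycloheptene closes by C7–C8 bond formation (7-exo with respect to both the C=O and the C7=C11 π-bonds) and the γ-lactone by the carbonylative [2+2+1] closure. Stereocontrol: C7 and C8 are set together in the metallacycle, where a chair-like cycloheptene with the C8–O and C7–C11 bonds both pseudo-equatorial should give the trans fusion, and the C10 methyl group selects the chair in which it is pseudo-axial (avoiding A(1,2) strain with C2 of the cyclopentene), which places it cis to C11 and trans to O8 as in the target. Selectivity needed: reaction at the internal rather than the terminal allene π-bond (the normal mode of allenyl carbonyl cyclocarbonylation, giving the exocyclic methylene), no ionisation of the C2 acetate (its alkene is tetrasubstituted and poorly coordinating) and no decarbonylation of the aldehyde (suppressed by CO pressure).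

Step 21
Reactants: 31 tert-butyldiphenylsilyl ether of the target
Product: 32 CNP0205574.1
Conditions: Bu4NF (2 equiv), AcOH (2 equiv), THF, 0 °C → rt
Reagents that add atoms: none
Why: Fluoride-mediated cleavage of the tert-butyldiphenylsilyl ether, buffered with acetic acid so that the acetates, the α-aryl lactone and the α-methylene lactone are not exposed to basic fluoride.

## Compound list

1 | tert-butyldimethyl(pent-4-yn-1-yloxy)silane | C#CCCCO[Si](C)(C)C(C)(C)C | starting material
2 | [5-(tert-butyldimethylsilyloxy)pent-1-en-2-yl]diisobutylalane | C=C(CCCO[Si](C)(C)C(C)(C)C)[Al](CC(C)C)CC(C)C | intermediate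
3 | 2-[5-(tert-butyldimethylsilyloxy)pent-1-en-2-yl]-4,4,5,5-tetramethyl-1,3,2-dioxaborolane | C=C(CCCO[Si](C)(C)C(C)(C)C)B1OC(C)(C)C(C)(C)O1 | intermediate
4 | 4-bromo-2-iodobenzoic acid | OC(=O)c1ccc(Br)cc1I | starting material
5 | 4-bromo-2-[5-(tert-butyldimethylsilyloxy)pent-1-en-2-yl]benzoic acid | C=C(CCCO[Si](C)(C)C(C)(C)C)c1cc(Br)ccc1C(=O)O | intermediate
6 | 4-bromo-2-[(2R)-5-(tert-butyldimethylsilyloxy)pentan-2-yl]benzoic acid | OC(=O)c1ccc(Br)cc1[C@H](C)CCCO[Si](C)(C)C(C)(C)C | intermediate
7 | {4-bromo-2-[(2R)-5-(tert-butyldimethylsilyloxy)pentan-2-yl]phenyl}methanol | OCc1ccc(Br)cc1[C@H](C)CCCO[Si](C)(C)C(C)(C)C | intermediate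
8 | tert-butyl({4-bromo-2-[(2R)-5-(tert-butyldimethylsilyloxy)pentan-2-yl]benzyl}oxy)diphenylsilane | CC(C)(C)[Si](OCc1ccc(Br)cc1[C@H](C)CCCO[Si](C)(C)C(C)(C)C)(c1ccccc1)c1ccccc1 | intermediate
9 | ethyl 2-(Ar1)acetate | CCOC(=O)Cc1ccc(CO[Si](c2ccccc2)(c2ccccc2)C(C)(C)C)c([C@H](C)CCCO[Si](C)(C)C(C)(C)C)c1 | intermediate
10 | ethyl 2-(Ar1)prop-2-enoate | C=C(C(=O)OCC)c1ccc(CO[Si](c2ccccc2)(c2ccccc2)C(C)(C)C)c([C@H](C)CCCO[Si](C)(C)C(C)(C)C)c1 | intermediate
11 | (S)-(+)-linalool, (3S)-3,7-dimethylocta-1,6-dien-3-ol | C=C[C@@](C)(O)CCC=C(C)C | starting material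
12 | (1S)-1-methylcyclopent-2-en-1-ol | C[C@@]1(O)C=CCC1 | intermediate
13 | trimethyl{[(1S)-1-methylcyclopent-2-en-1-yl]oxy}silane | C[C@@]1(O[Si](C)(C)C)C=CCC1 | intermediate
14 | (4S)-4-methyl-4-(trimethylsilyloxy)cyclopent-2-en-1-one | C[C@@]1(O[Si](C)(C)C)C=CC(=O)C1 | intermediate
15 | ethyl 2-(Ar1)-3-[2-methyl-5-oxo-2-(trimethylsilyloxy)cyclopent-3-en-1-yl]propanoate; quaternary carbon as in 14; epimers at C3 and C17 | CCOC(=O)C(CC1C(=O)C=C[C@@]1(C)O[Si](C)(C)C)c1ccc(CO[Si](c2ccccc2)(c2ccccc2)C(C)(C)C)c([C@H](C)CCCO[Si](C)(C)C(C)(C)C)c1 | intermediate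
16 | ethyl 2-(Ar1)-3-(2-hydroxy-2-methyl-5-oxocyclopent-3-en-1-yl)propanoate; quaternary carbon as in 14; epimers at C3 and C17 | CCOC(=O)C(CC1C(=O)C=C[C@@]1(C)O)c1ccc(CO[Si](c2ccccc2)(c2ccccc2)C(C)(C)C)c([C@H](C)CCCO[Si](C)(C)C(C)(C)C)c1 | intermediate
17 | 3-(Ar1)-7a-methyl-3,4,4a,7a-tetrahydrocyclopenta[b]pyran-2,5-dione; cis ring fusion with C3 and C4 arranged as in the target; both epimers at C17 | O=C1C=C[C@@]2(C)OC(=O)C(c3ccc(CO[Si](c4ccccc4)(c4ccccc4)C(C)(C)C)c([C@H](C)CCCO[Si](C)(C)C(C)(C)C)c3)C[C@@H]12 | intermediate
18 | C1,C5-epoxide of 17 (oxirane drawn anti to the lactone ring; its configuration is of no consequence); both epimers at C17 | O=C1[C@@H]2O[C@@H]2[C@@]3(C)OC(=O)C(c4ccc(CO[Si](c5ccccc5)(c5ccccc5)C(C)(C)C)c([C@H](C)CCCO[Si](C)(C)C(C)(C)C)c4)C[C@@H]13 | intermediate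
19 | bicyclic lactone 1,3-dione, 3-(Ar1)-7a-methyltetrahydrocyclopenta[b]pyran-2,5,7-trione (drawn as diketone); both epimers at C17 | O=C1CC(=O)[C@@]2(C)OC(=O)C(c3ccc(CO[Si](c4ccccc4)(c4ccccc4)C(C)(C)C)c([C@H](C)CCCO[Si](C)(C)C(C)(C)C)c3)C[C@@H]12 | intermediate
20 | (E)-but-2-enal (crotonaldehyde) | C/C=C/C=O | starting material
21 | tricyclic lactol: C1-alkylated dione closed as hemiacetal between C8 and the enol oxygen on C2; C10 S; anomers; C17 epimers | OC1C[C@H](C)C2=C(O1)[C@@H]3CC(c4ccc(CO[Si](c5ccccc5)(c5ccccc5)C(C)(C)C)c([C@H](C)CCCO[Si](C)(C)C(C)(C)C)c4)C(=O)O[C@]3(C)C2=O | intermediate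
22 | methyl acetal of 21 (vinylogous ester with C5 ketone); C10 S; anomers; C17 epimers | COC1C[C@H](C)C2=C(O1)[C@@H]3CC(c4ccc(CO[Si](c5ccccc5)(c5ccccc5)C(C)(C)C)c([C@H](C)CCCO[Si](C)(C)C(C)(C)C)c4)C(=O)O[C@]3(C)C2=O | intermediate
23 | lithium enolate of the δ-lactone of 22 | COC1C[C@H](C)C2=C(O1)[C@@H]3CC(c4ccc(CO[Si](c5ccccc5)(c5ccccc5)C(C)(C)C)c([C@H](C)CCCO[Si](C)(C)C(C)(C)C)c4)=C(O[Li])O[C@]3(C)C2=O | intermediate
24 | C5 tertiary carbinol carrying the prop-2-ynyl group; C17 R; epimers at C5 and at the acetal carbon | COC1C[C@H](C)C2=C(O1)[C@@H]3C[C@H](c4ccc(CO[Si](c5ccccc5)(c5ccccc5)C(C)(C)C)c([C@H](C)CCCO[Si](C)(C)C(C)(C)C)c4)C(=O)O[C@]3(C)C2(O)CC#C | intermediate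
25 | enone dimethyl acetal: C2 ketone, C1=C5, C5 prop-2-ynyl, C1 (2S)-4,4-dimethoxybutan-2-yl, cis-fused δ-lactone with (17R)-Ar2 | COC(OC)C[C@H](C)C1=C(CC#C)[C@@]2(C)OC(=O)[C@@H](c3ccc(CO[Si](c4ccccc4)(c4ccccc4)C(C)(C)C)c([C@H](C)CCCO)c3)C[C@H]2C1=O | intermediate
26 | (2R) allylic alcohol of 25, hydroxyl cis to C18 | COC(OC)C[C@H](C)C1=C(CC#C)[C@@]2(C)OC(=O)[C@@H](c3ccc(CO[Si](c4ccccc4)(c4ccccc4)C(C)(C)C)c([C@H](C)CCCO)c3)C[C@H]2[C@H]1O | intermediate
27 | diacetate: C2 acetate and Ar3 | COC(OC)C[C@H](C)C1=C(CC#C)[C@@]2(C)OC(=O)[C@@H](c3ccc(CO[Si](c4ccccc4)(c4ccccc4)C(C)(C)C)c([C@H](C)CCCOC(C)=O)c3)C[C@H]2[C@H]1OC(C)=O | intermediate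
28 | Mannich base: C5 4-(diisopropylamino)but-2-ynyl | COC(OC)C[C@H](C)C1=C(CC#CCN(C(C)C)C(C)C)[C@@]2(C)OC(=O)[C@@H](c3ccc(CO[Si](c4ccccc4)(c4ccccc4)C(C)(C)C)c([C@H](C)CCCOC(C)=O)c3)C[C@H]2[C@H]1OC(C)=O | intermediate
29 | allene: C5 buta-2,3-dienyl, C8 dimethyl acetal | COC(OC)C[C@H](C)C1=C(CC=C=C)[C@@]2(C)OC(=O)[C@@H](c3ccc(CO[Si](c4ccccc4)(c4ccccc4)C(C)(C)C)c([C@H](C)CCCOC(C)=O)c3)C[C@H]2[C@H]1OC(C)=O | intermediate
30 | allenyl aldehyde: C5 buta-2,3-dienyl, C1 (2S)-4-oxobutan-2-yl | O=CC[C@H](C)C1=C(CC=C=C)[C@@]2(C)OC(=O)[C@@H](c3ccc(CO[Si](c4ccccc4)(c4ccccc4)C(C)(C)C)c([C@H](C)CCCOC(C)=O)c3)C[C@H]2[C@H]1OC(C)=O | intermediate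
31 | benzylic tert-butyldiphenylsilyl ether of the target | C=C1C(=O)O[C@H]2C[C@H](C)C3=C(C[C@H]12)[C@@]1(C)OC(=O)[C@@H](c2ccc(CO[Si](c4ccccc4)(c4ccccc4)C(C)(C)C)c([C@H](C)CCCOC(C)=O)c2)C[C@H]1[C@H]3OC(C)=O | intermediate
32 | CNP0205574.1 | C=C1C(=O)O[C@H]2C[C@H](C)C3=C(C[C@H]12)[C@@]1(C)OC(=O)[C@@H](c2ccc(CO)c([C@H](C)CCCOC(C)=O)c2)C[C@H]1[C@H]3OC(C)=O | target

## Step count and risks

Total step count: 21. Longest linear sequence: 19 steps (steps 1–7, then 10–21).

Steps most likely to fail:

1. Step 20 (proposed new method). The seven-membered ring may fail to close (oligomerisation through intermolecular coupling, or decarbonylation of the aldehyde). The ring fusion may come out cis, or the allylic acetate may ionise at the metal. Fallback from 30, returning at 31: the two bonds are made in separate, precedented operations. Hexabutylditin and [Pd(η3-C3H5)Cl]2 (THF, rt) should add the distannane across the terminal allene π-bond, and the 2-stannylallylstannane so formed adds through C7 to the aldehyde, a known cyclisation of allenyl aldehydes, to give after work-up the cycloheptenol vinylstannane F1. Iododestannylation (I2, CH2Cl2, 0 °C) gives the vinyl iodide F2. Carbonylative lactonisation (Pd(PPh3)4, CO 1 atm, Et3N, MeCN, 60 °C) then closes the α-methylene lactone and returns to 31. If the allylation favoured the cis alcohol, C8 would be inverted at the stage of F2 by oxidation and reduction before the carbonylation.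

2. Step 15. The Grignard reagent may attack the lactone if enolisation is incomplete, allenyl instead of propargyl transfer may compete, and the skipped enyne may isomerise during the acid treatment. Fallback from 22, returning at 25: the basic organomagnesium reagent and the enolate masking are given up in favour of a non-basic Barbier reagent. Acetal 22 is first equilibrated at C17 with DBU (toluene, 60 °C; no enolisable ketone is present) to the single epimer, (17R)-acetal F3. This is treated with propargyl bromide and Zn dust (THF/saturated aqueous NH4Cl, 0 °C → rt); allenylzinc bromide adds to ketone carbonyls but not to lactones, so carbinol 24 should result, and the same acid treatment converts it into 25.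

3. Step 16. Hydride may be delivered with poor facial selectivity, because the angular methyl group on C4 lies on the face that the C18 methylene leaves open. Fallback from 25, returning at 27: the alcohols are separated; 26 is acetylated as planned, and the C2-epimeric diol F4 is converged by Mitsunobu esterification with acetic acid (PPh3, DIAD, THF, 0 °C → rt). This inverts C2 and acetylates the primary alcohol in the same operation, giving diacetate 27.

Further compounds
F1 | step 20 | cycloheptenol vinylstannane: C8 hydroxyl, C7 1-(tributylstannyl)vinyl, trans as in the target | O[C@H]2C[C@H](C)C3=C(C[C@@H]2C(=C)[Sn](CCCC)(CCCC)CCCC)[C@@]1(C)OC(=O)[C@@H](c2ccc(CO[Si](c4ccccc4)(c4ccccc4)C(C)(C)C)c([C@H](C)CCCOC(C)=O)c2)C[C@H]1[C@H]3OC(C)=O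
F2 | step 20 | vinyl iodide: C8 hydroxyl, C7 1-iodovinyl | O[C@H]2C[C@H](C)C3=C(C[C@@H]2C(=C)I)[C@@]1(C)OC(=O)[C@@H](c2ccc(CO[Si](c4ccccc4)(c4ccccc4)C(C)(C)C)c([C@H](C)CCCOC(C)=O)c2)C[C@H]1[C@H]3OC(C)=O
F3 | step 15 | (17R)-acetal, single C17 epimer of 22 | COC1C[C@H](C)C2=C(O1)[C@@H]3C[C@H](c4ccc(CO[Si](c5ccccc5)(c5ccccc5)C(C)(C)C)c([C@H](C)CCCO[Si](C)(C)C(C)(C)C)c4)C(=O)O[C@]3(C)C2=O
F4 | step 16 | C2-epimeric diol (C2 epimer of 26) | COC(OC)C[C@H](C)C1=C(CC#C)[C@@]2(C)OC(=O)[C@@H](c3ccc(CO[Si](c4ccccc4)(c4ccccc4)C(C)(C)C)c([C@H](C)CCCO)c3)C[C@H]2[C@@H]1O
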